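## Analysis of the target

Target 20 is a six-carbon polyol chain attached to a bis-oxazole. Ring A is a 2,4-disubstituted oxazole and ring B a 5-monosubstituted oxazole with free C2–H and C4–H; one methylene joins C2 of ring A to C5 of ring B. The chain is numbered from the carbinol carbon on C4 of ring A: C1 carries the palmitate, C2 is a methylene, C3, C4 and C5 carry free hydroxyls, and C6 is a methyl group. The configuration is 1R,3S,4R,5S, with C3/C4 erythro and C4/C5 threo, which is the C3–C5 pattern of 2-deoxy-L-fucose; C1 lies 1,3 to C3 across the methylene and has no neighbour that controls it directly. Sensitive points are the secondary ester on a heteroaryl carbinol 1,3 to a hydroxyl (acyl migration, solvolysis), the doubly activated inter-ring methylene, and the acidic C2–H of ring B, whose metalated form opens to an isocyano enolate. The synthesis is hard for two reasons: only C1 of four similar hydroxyls may be acylated, and the heteroaromatic half tolerates neither strong base nor organolithium reagents. The strategy rests on reading C1–C6 as a ring-opened 1-C-substituted L-fucal. C3, C4, C5 and the methyl group come with the sugar, the glycal C2 is the chain methylene, and the enol ether carbon C1 is both the sp2 coupling site for the bond to C4 of ring A and a masked ketone from which the C1 carbinol is made.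

## Retrosynthetic reasoning

**Si–O bonds (20 to 19).** The three free hydroxyls are disconnected last, as the two tert-butyldimethylsilyl ethers and one triethylsilyl ether of 19. With the palmitate already on C1 and every other oxygen blocked, no regioselective acylation is needed. The forward step only has to cleave Si–O bonds without moving or hydrolysing the ester, which calls for an acidic fluoride source and not a basic one.

**Ester C–O bond (19 to 17 and 18).** The acyl–oxygen bond is cut to give alcohol 17, whose only free hydroxyl is at C1, and palmitoyl chloride 18. The lipophilic chain therefore enters late, and the intermediates before it stay easy to handle.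

**C1–H bond (17 to 16).** The C1 stereocentre is traced back to ketone 16. C1 is flanked by a flat heteroaryl ring and a methylene, the size difference a chiral oxazaborolidine can read. C1 is thus set by the reagent, independently of C3–C5, after the carbon skeleton is complete.

**C5–O–Si bond and the C1 carbonyl (16 to 14 and 13).** A ketone with an adjacent methylene and a δ-oxygen is the hydrate of a cyclic enol ether whose ring oxygen is the C5 oxygen. Retro-hydration therefore closes the pyran and leads to the 1-C-heteroaryl glycal 13. In the forward direction hydration gives hemiketal 14, not a free ketone. Hemiketal 14 is in ring–chain equilibrium with hydroxy ketone 15, and silylation of the C5 hydroxyl of 15 locks the open form as 16.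

**C1–C4(ring A) bond (13 to 7 and 12), the key disconnection.** The sp2–sp2 bond between the glycal carbon and ring A is cut. This divides the molecule into a complete carbohydrate half and a complete heteroaromatic half, and no stereocentre is at stake in the coupling. Tin is placed on the glycal (12) and the triflate on ring A (7), because the opposite polarity would need a 4-metalated oxazole in the presence of the acidic methylene and the C2–H of ring B.

**C–Sn bond and protecting groups (12 to 10, 9 and 8).** Stannane 12 comes from silyl glycal 10 through the C1-lithiated glycal 11. Glycal 10 is the bis-silyl ether of L-fucal 9, obtained from the commercial diacetate 8. The silyl ethers are chosen because they survive the lithiation and are removed together at the end.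

**Ring A (7 to 6, 5, 3, 4 and 1).** The triflate S–O bond is cut to oxazolone 6. The O1–C5 bond of 6 is cut to imide 5 (an intramolecular O-alkylation in the forward sense), and the imide N–acyl bond to amide 3 and chloroacetyl chloride 4, which supplies C4 and C5 of ring A. Amide 3 comes from acid 1 through acyl imidazole 2. Ring B and the methylene are therefore bought complete and never built.

## Alternatives that were turned down

**Alternative 1:** gold-catalysed annulation of an alkyne and an amide to build ring A.
- *Disconnection:* the O1–C5 and N3–C4 bonds of ring A. The fragments are amide 3 and the protected oct-1-yne-3,5,6,7-tetraol A2 (3-O-triethylsilyl, 5-O-tert-butyldimethylsilyl, 6,7-O-isopropylidene), whose propargylic carbon is chain C1.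
- *Forward key step:* (Mor-DalPhos)AuNTf2 activates the alkyne of A2, 8-methylquinoline N-oxide A3 transfers oxygen to give an α-oxo gold carbene, and amide 3 is captured and cyclodehydrated to the protected bis-oxazole A1.
- *For:* ring A is formed in the step that joins the halves, with the 2,4-pattern fixed by the mechanism. No tin is used, and the heteroaromatic half needs one step from acid 1 instead of four.
- *Against:* A2 must already hold all four stereocentres, including the propargylic C1 carbinol, so a reagent-controlled alkynylation and a multistep protecting-group sequence come before the key step. In the annulation C1 sits next to the carbonyl of the carbene intermediate. The C1 and C3 ether oxygens are placed for 4- or 6-membered intramolecular capture of the carbene, which competes with the weakly nucleophilic amide. After the annulation C1 still has to be unmasked selectively and acylated.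
- *Comparison:* the overall length is similar to the chosen route, and Alternative 1 is stronger in atom economy and in forming ring A during the union. The chosen strategy instead couples through a cross-coupling that touches no stereocentre, takes three stereocentres from the sugar, and sets C1 only after ring A is in place.

**Alternative 2:** lipase–ruthenium dynamic kinetic resolution installing the palmitate and C1.
- *Disconnection:* the ester O–acyl bond together with the C1 configuration. The C3≡C4 triple bond stands in for the C3/C4 diol.
- *Forward key step:* immobilised Burkholderia cepacia lipase transfers the acyl group of 4-chlorophenyl palmitate A6 to the 1R epimer of the hex-3-yn-1-ol A5 ((5S)-5-silyloxy, both C1 epimers), while (η5-C5Ph5)Ru(CO)2Cl activated by KOtBu epimerises C1 through the ketone, giving palmitate A4.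
- *For:* the ester and C1 are set in one catalytic operation with no protecting group on C1, both epimers are funnelled to product, and a long-chain acyl donor suits a lipase.
- *Against:* the empirical size rule for lipases needs one small substituent on the carbinol, whereas A5 carries a bis-oxazole and a silyloxy-alkynyl chain. The alkoxide-activated ruthenium catalyst meets the acidic inter-ring methylene and two coordinating oxazole nitrogens. C3 and C4 remain to be made after the key step by semihydrogenation to the Z-alkene and cis-dihydroxylation. The target needs the C4 hydroxyl threo to the C5 oxygen, whereas osmylation of an allylic ether normally gives the erythro relationship, and catalytic asymmetric dihydroxylation is least selective for cis-disubstituted alkenes. The palmitate can also migrate to the new C3 hydroxyl.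
- *Comparison:* Alternative 2 is the stronger answer for C1 and is shorter on paper. The chosen strategy gives certainty at C3, C4 and C5 in its place and keeps the ester out of all stereochemistry-forming steps.

**Alternative 3:** nickel electroreductive coupling forging the inter-oxazole methylene.
- *Disconnection:* the bond from C2 of ring A to the methylene. The fragments are the 2-chloro ring A fragment A8, which carries the complete palmitoylated and protected chain, and 5-(chloromethyl)oxazole A9.
- *Forward key step:* cathodic reduction with NiBr2(dme) and a 2,2'-bipyridine-type ligand. Low-valent nickel inserts into the C2–Cl bond of A8, captures the heteroarylmethyl radical from A9 and reductively eliminates to the protected target A7.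
- *For:* it is the most convergent union. Ring B and the acidic methylene appear only at the end, so no earlier step has to tolerate them, and no organometallic reagent is needed.
- *Against:* the disconnection does nothing for the four stereocentres, so A8 needs its own long stereocontrolled synthesis. The most valuable intermediate is exposed to low-valent nickel and a cathode while carrying a heteroaryl-methyl ester whose C–O bond can be cleaved reductively. A9 alkylates oxazole nitrogen and homocouples. The product methylene is acidic toward electrogenerated base.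
- *Comparison:* Alternative 3 is stronger in convergence and in keeping the methylene out of a long sequence. The chosen strategy instead takes its risk early, on two small and cheap fragments, and obtains the stereochemistry from the chiral pool.

Key step: step 8

## Route

Assumption: 3,4-di-O-acetyl-L-fucal 8 and 2-(1,3-oxazol-5-yl)acetic acid 1 are taken as catalogue compounds. If 8 had to be made, it would come from L-fucose by peracetylation, HBr/AcOH and Zn reduction.

Step 1
Reactants: 1 2-(1,3-oxazol-5-yl)acetic acid
Product: 3 2-(1,3-oxazol-5-yl)acetamide, via 1-[(1,3-oxazol-5-yl)acetyl]imidazole 2 (not isolated)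
Conditions: CDI (1.1 equiv), THF, rt; then 28% aq NH3, 0 °C → rt
Reagents that add atoms: ammonia, N
Why: Activation of the acid as its acyl imidazole and aminolysis is a standard primary amide synthesis; the neutral conditions avoid ketene formation and leave ring B and the methylene untouched.

Step 2
Reactants: 3 2-(1,3-oxazol-5-yl)acetamide; 4 chloroacetyl chloride
Product: 5 2-chloro-N-[(1,3-oxazol-5-yl)acetyl]acetamide
Conditions: toluene, 100 °C, N2 sweep; NaHCO3 work-up
Reagents that add atoms: none
Why: N-Acylation of a primary amide by an acid chloride without base gives the imide, with HCl leaving as gas; the weakly basic nitrogen of ring B is not acylated productively.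

Step 3
Reactants: 5 2-chloro-N-[(1,3-oxazol-5-yl)acetyl]acetamide
Product: 6 2-(1,3-oxazol-5-ylmethyl)-1,3-oxazol-4(5H)-one
Conditions: NaH (1.05 equiv), DME, 0 °C → rt
Reagents that add atoms: none
Why: The imide N–H is the most acidic site; the oxygen of the resulting ambident anion displaces chloride in a 5-exo-tet O-alkylation, the usual closure to 2-substituted oxazol-4(5H)-ones, and one equivalent of base leaves the methylene alone.

Step 4
Reactants: 6 2-(1,3-oxazol-5-ylmethyl)-1,3-oxazol-4(5H)-one
Product: 7 2-(1,3-oxazol-5-ylmethyl)-1,3-oxazol-4-yl trifluoromethanesulfonate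
Conditions: Tf2O (1.1 equiv), 2,6-lutidine, CH2Cl2, −78 °C
Reagents that add atoms: trifluoromethanesulfonic anhydride, O=S(=O)(OS(=O)(=O)C(F)(F)F)C(F)(F)F
Why: Enolisation toward the aromatic 4-hydroxyoxazole tautomer and O-sulfonylation is the established route to oxazol-4-yl triflates; whichever tautomer of 6 is present, O-triflation leads to the aromatic ring, and the low temperature keeps the ring B nitrogen from reacting.

Step 5
Reactants: 8 3,4-di-O-acetyl-L-fucal
Product: 9 L-fucal (1,5-anhydro-2,6-dideoxy-L-lyxo-hex-1-enitol)
Conditions: K2CO3 (0.1 equiv), MeOH, rt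
Reagents that add atoms: none
Why: Zemplén-type transesterification removes both acetates under conditions to which the acid-sensitive enol ether is inert.

Step 6
Reactants: 9 L-fucal
Product: 10 3,4-bis-O-(tert-butyldimethylsilyl)-L-fucal
Conditions: TBSCl (3 equiv), imidazole (6 equiv), DMAP (cat.), DMF, 45 °C
Reagents that add atoms: tert-butyldimethylsilyl chloride, CC(C)(C)[Si](C)(C)Cl
Why: Silylation of both secondary hydroxyls; the axial C4 hydroxyl is the slower one, hence the excess reagent and warming, and the basic medium protects the glycal.

Step 7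
Reactants: 10 3,4-bis-O-(tert-butyldimethylsilyl)-L-fucal
Product: 12 3,4-bis-O-(tert-butyldimethylsilyl)-1-(tributylstannyl)-L-fucal, via 1-lithio glycal 11 (not isolated)
Conditions: t-BuLi (3.5 equiv), THF, −78 → 0 °C; then Bu3SnCl, −78 °C → rt; Et3N-deactivated silica
Reagents that add atoms: tributyltin chloride, CCCC[Sn](Cl)(CCCC)CCCC
Why: Vinylic deprotonation at C1 of a silyl-protected glycal, acidified and directed by the ring oxygen, followed by lithium–tin exchange is the standard entry to 1-stannyl glycals; the 6-deoxy substrate has no primary silyl ether, the stereocentres are not involved, and the acid-labile stannane is purified on base-washed silica.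

Step 8
Reactants: 7 2-(1,3-oxazol-5-ylmethyl)-1,3-oxazol-4-yl trifluoromethanesulfonate; 12 3,4-bis-O-(tert-butyldimethylsilyl)-1-(tributylstannyl)-L-fucal
Product: 13 1-C-[2-(1,3-oxazol-5-ylmethyl)-1,3-oxazol-4-yl]-3,4-bis-O-(tert-butyldimethylsilyl)-L-fucal
Conditions: Pd(PPh3)4 (10 mol %), CuI (20 mol %), LiCl (3 equiv), degassed DMF, 60 °C; aq KF work-up
Reagents that add atoms: none
Why: This is a Stille coupling: zerovalent palladium inserts into the C4–O bond of triflate 7, chloride from LiCl replaces triflate on the divalent palladium intermediate, the glycal alkenyl group is transferred from tin (assisted by CuI, which takes up free phosphine and can relay the alkenyl group through copper), and reductive elimination forms the C1–C4(ring A) bond. The closest known reaction types are the coupling of 1-stannyl glycals with aryl electrophiles to C-aryl glycals and the coupling of oxazol-4-yl triflates with alkenyl stannanes. No ring is closed and no stereocentre is formed; C3, C4 and C5 are remote from the reacting carbon and pass through unchanged. The step needs transfer of the alkenyl group and not a butyl group, which the much faster migration of sp2 carbon from tin secures. It needs reaction only at the triflate, which is the sole electrophilic C–O or C–X bond in either partner. It also needs the stannane to survive until transmetalation, which the neutral, anhydrous and oxygen-free medium secures. Because no base is present, the acidic C2–H of ring B and the inter-ring methylene are not touched.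

Step 9
Reactants: 13 1-C-[2-(1,3-oxazol-5-ylmethyl)-1,3-oxazol-4-yl]-3,4-bis-O-(tert-butyldimethylsilyl)-L-fucal
Product: 14 1-C-[2-(1,3-oxazol-5-ylmethyl)-1,3-oxazol-4-yl]-3,4-bis-O-(tert-butyldimethylsilyl)-2,6-dideoxy-L-lyxo-hexopyranose (hemiketal, both anomers)
Conditions: PPh3·HBr (10 mol %), THF/H2O (10:1), 0 °C → rt
Reagents that add atoms: water, O
Why: Acid-catalysed hydration of the enol ether: protonation at C2 gives an oxocarbenium ion stabilised by the ring oxygen and ring A, and water adds at C1 to give the hemiketal; the anomeric configuration is irrelevant because both anomers open to the same ketone, and silyl ethers are poor leaving groups, so Ferrier-type allylic substitution should not compete.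

Step 10
Reactants: 14 1-C-[2-(1,3-oxazol-5-ylmethyl)-1,3-oxazol-4-yl]-3,4-bis-O-(tert-butyldimethylsilyl)-2,6-dideoxy-L-lyxo-hexopyranose
Product: 16 (3S,4R,5S)-3,4-bis(tert-butyldimethylsilyloxy)-1-[2-(1,3-oxazol-5-ylmethyl)-1,3-oxazol-4-yl]-5-(triethylsilyloxy)hexan-1-one, via open-chain hydroxy ketone 15 (not isolated)
Conditions: TESCl (2 equiv), imidazole (4 equiv), DMAP (0.2 equiv), DMF, 0 °C → rt
Reagents that add atoms: chlorotriethylsilane, CC[Si](Cl)(CC)CC
Why: Silylative opening of a lactol to a δ-silyloxy ketone: imidazole catalyses the ring–chain equilibrium, the secondary C5 hydroxyl of the open tautomer 15 is silylated, and the tertiary anomeric hydroxyl of 14 is too hindered for the silyl chloride, so the equilibrium drains through 15.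

Step 11
Reactants: 16 (3S,4R,5S)-3,4-bis(tert-butyldimethylsilyloxy)-1-[2-(1,3-oxazol-5-ylmethyl)-1,3-oxazol-4-yl]-5-(triethylsilyloxy)hexan-1-one
Product: 17 (1R,3S,4R,5S)-3,4-bis(tert-butyldimethylsilyloxy)-1-[2-(1,3-oxazol-5-ylmethyl)-1,3-oxazol-4-yl]-5-(triethylsilyloxy)hexan-1-ol
Conditions: (S)-2-methyl-CBS-oxazaborolidine (1.0 equiv), BH3·SMe2 (1.5 equiv), THF, −30 °C; MeOH quench
Reagents that add atoms: none
Why: Corey–Bakshi–Shibata reduction of a heteroaryl alkyl ketone: the ketone binds the (S)-oxazaborolidine with ring A as the large group and the C2 methylene as the small one, and hydride goes to the Si face (O > ring A > C2) to give 1R, by analogy with acetophenone giving the R alcohol; a full equivalent of catalyst and excess borane allow for weak binding of borane to the oxazole nitrogens.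

Step 12
Reactants: 17 (1R,3S,4R,5S)-3,4-bis(tert-butyldimethylsilyloxy)-1-[2-(1,3-oxazol-5-ylmethyl)-1,3-oxazol-4-yl]-5-(triethylsilyloxy)hexan-1-ol; 18 palmitoyl chloride
Product: 19 (1R,3S,4R,5S)-3,4-bis(tert-butyldimethylsilyloxy)-1-[2-(1,3-oxazol-5-ylmethyl)-1,3-oxazol-4-yl]-5-(triethylsilyloxy)hexyl hexadecanoate
Conditions: pyridine, DMAP (0.1 equiv), CH2Cl2, 0 °C → rt
Reagents that add atoms: none
Why: DMAP-catalysed acylation of the only free hydroxyl; the C–O bond at C1 is not broken, so the configuration is retained.

Step 13
Reactants: 19 (1R,3S,4R,5S)-3,4-bis(tert-butyldimethylsilyloxy)-1-[2-(1,3-oxazol-5-ylmethyl)-1,3-oxazol-4-yl]-5-(triethylsilyloxy)hexyl hexadecanoate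
Product: 20 (1R,3S,4R,5S)-3,4,5-trihydroxy-1-[2-(1,3-oxazol-5-ylmethyl)-1,3-oxazol-4-yl]hexyl hexadecanoate
Conditions: HF·pyridine, THF/pyridine, 0 °C → rt
Reagents that add atoms: none
Why: Fluoride-driven cleavage of the three silyl ethers under buffered acidic conditions, which is standard for global desilylation next to esters; acyl migration is base-promoted and should stay slow here, and no stereocentre is touched.

## Compound list

1 | 2-(1,3-oxazol-5-yl)acetic acid | OC(=O)Cc1cnco1 | starting material
2 | 1-[(1,3-oxazol-5-yl)acetyl]imidazole (not isolated) | O=C(Cc1cnco1)n1ccnc1 | intermediate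
3 | 2-(1,3-oxazol-5-yl)acetamide | NC(=O)Cc1cnco1 | intermediate
4 | chloroacetyl chloride | ClCC(=O)Cl | starting material
5 | 2-chloro-N-[(1,3-oxazol-5-yl)acetyl]acetamide | O=C(CCl)NC(=O)Cc1cnco1 | intermediate
6 | 2-(1,3-oxazol-5-ylmethyl)-1,3-oxazol-4(5H)-one | O=C1COC(Cc2cnco2)=N1 | intermediate
7 | 2-(1,3-oxazol-5-ylmethyl)-1,3-oxazol-4-yl trifluoromethanesulfonate | FC(F)(F)S(=O)(=O)Oc1coc(Cc2cnco2)n1 | intermediate
8 | 3,4-di-O-acetyl-L-fucal | C[C@@H]1OC=C[C@H](OC(C)=O)[C@@H]1OC(C)=O | starting material
9 | L-fucal (1,5-anhydro-2,6-dideoxy-L-lyxo-hex-1-enitol) | C[C@@H]1OC=C[C@H](O)[C@@H]1O | intermediate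
10 | 3,4-bis-O-(tert-butyldimethylsilyl)-L-fucal | C[C@@H]1OC=C[C@H](O[Si](C)(C)C(C)(C)C)[C@@H]1O[Si](C)(C)C(C)(C)C | intermediate
11 | 3,4-bis-O-(tert-butyldimethylsilyl)-1-lithio-L-fucal (not isolated) | C[C@@H]1OC([Li])=C[C@H](O[Si](C)(C)C(C)(C)C)[C@@H]1O[Si](C)(C)C(C)(C)C | intermediate
12 | 3,4-bis-O-(tert-butyldimethylsilyl)-1-(tributylstannyl)-L-fucal | C[C@@H]1OC([Sn](CCCC)(CCCC)CCCC)=C[C@H](O[Si](C)(C)C(C)(C)C)[C@@H]1O[Si](C)(C)C(C)(C)C | intermediate
13 | 1-C-[2-(1,3-oxazol-5-ylmethyl)-1,3-oxazol-4-yl]-3,4-bis-O-(tert-butyldimethylsilyl)-L-fucal | C[C@@H]1OC(c2coc(Cc3cnco3)n2)=C[C@H](O[Si](C)(C)C(C)(C)C)[C@@H]1O[Si](C)(C)C(C)(C)C | intermediate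
14 | 1-C-[2-(1,3-oxazol-5-ylmethyl)-1,3-oxazol-4-yl]-3,4-bis-O-(tert-butyldimethylsilyl)-2,6-dideoxy-L-lyxo-hexopyranose (hemiketal, both anomers) | C[C@@H]1OC(O)(c2coc(Cc3cnco3)n2)C[C@H](O[Si](C)(C)C(C)(C)C)[C@@H]1O[Si](C)(C)C(C)(C)C | intermediate
15 | (3S,4R,5S)-3,4-bis(tert-butyldimethylsilyloxy)-5-hydroxy-1-[2-(1,3-oxazol-5-ylmethyl)-1,3-oxazol-4-yl]hexan-1-one (not isolated) | O=C(C[C@H](O[Si](C)(C)C(C)(C)C)[C@H](O[Si](C)(C)C(C)(C)C)[C@H](C)O)c1coc(Cc2cnco2)n1 | intermediate
16 | (3S,4R,5S)-3,4-bis(tert-butyldimethylsilyloxy)-1-[2-(1,3-oxazol-5-ylmethyl)-1,3-oxazol-4-yl]-5-(triethylsilyloxy)hexan-1-one | O=C(C[C@H](O[Si](C)(C)C(C)(C)C)[C@H](O[Si](C)(C)C(C)(C)C)[C@H](C)O[Si](CC)(CC)CC)c1coc(Cc2cnco2)n1 | intermediate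
17 | (1R,3S,4R,5S)-3,4-bis(tert-butyldimethylsilyloxy)-1-[2-(1,3-oxazol-5-ylmethyl)-1,3-oxazol-4-yl]-5-(triethylsilyloxy)hexan-1-ol | O[C@H](C[C@H](O[Si](C)(C)C(C)(C)C)[C@H](O[Si](C)(C)C(C)(C)C)[C@H](C)O[Si](CC)(CC)CC)c1coc(Cc2cnco2)n1 | intermediate
18 | palmitoyl chloride (hexadecanoyl chloride) | CCCCCCCCCCCCCCCC(=O)Cl | starting material
19 | (1R,3S,4R,5S)-3,4-bis(tert-butyldimethylsilyloxy)-1-[2-(1,3-oxazol-5-ylmethyl)-1,3-oxazol-4-yl]-5-(triethylsilyloxy)hexyl hexadecanoate | CCCCCCCCCCCCCCCC(=O)O[C@H](C[C@H](O[Si](C)(C)C(C)(C)C)[C@H](O[Si](C)(C)C(C)(C)C)[C@H](C)O[Si](CC)(CC)CC)c1coc(Cc2cnco2)n1 | intermediate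
20 | (1R,3S,4R,5S)-3,4,5-trihydroxy-1-[2-(1,3-oxazol-5-ylmethyl)-1,3-oxazol-4-yl]hexyl hexadecanoate (CNP0240423.1) | CCCCCCCCCCCCCCCC(=O)O[C@H](C[C@H](O)[C@H](O)[C@H](C)O)c1coc(Cc2cnco2)n1 | target

## Step count and least certain steps

Total step count: 13. Longest linear sequence: 10 steps (steps 1–4 and 8–13, from acid 1); the sugar branch reaches the target in 9 steps (steps 5–13).

**Step 8 (key step).** The stannyl group is most likely lost by protonolysis or oxidative homocoupling before transmetalation, because the α-alkoxy alkenyl tin centre is hindered and acid-labile, while the triflate is slowly hydrolysed by adventitious water. The fallback replaces tin by boron. It sets out from silyl glycal 10, which is lithiated as in step 7 and quenched with 2-isopropoxy-4,4,5,5-tetramethyl-1,3,2-dioxaborolane to give 3,4-bis-O-(tert-butyldimethylsilyl)-1-(4,4,5,5-tetramethyl-1,3,2-dioxaborolan-2-yl)-L-fucal F1. Suzuki–Miyaura coupling of the boronate with triflate 7 (Pd(dppf)Cl2, K3PO4, dioxane/H2O, 50 °C) returns to the route at coupled glycal 13.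

**Step 10.** The ring–chain equilibrium may lie so far on the closed side, or open so slowly, that silylation stalls or goes to the anomeric oxygen of the hemiketal. The fallback opens the ring at carbon instead of trapping the oxygen. It sets out from hemiketal 14, which with propane-1,3-dithiol and BF3·OEt2 (CH2Cl2, −40 °C) should give the open-chain hydroxy 1,3-dithiane F2, in which the ketone carbon is held as a dithioketal and cannot re-close. The C5 hydroxyl is then silylated (TESCl, imidazole, DMF) to the silyl ether F3, and oxidative removal of the dithiane (PhI(OCOCF3)2, MeCN/H2O, 0 °C) returns to the route at ketone 16.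

**Step 11.** Facial selectivity may be poor, because the C2 methylene carries a bulky β-branched chain that narrows the size difference to ring A, and borane bound to an oxazole nitrogen can reduce the ketone outside the catalyst. The fallback is stereoconvergent and does not depend on reagent control. It sets out from ketone 16, which is reduced with NaBH4 (MeOH, −20 °C) to alcohol 17 and its epimer, the (1S,3S,4R,5S)-alcohol F4. The two are diastereomers and are separated by chromatography. Alcohol 17 goes on to step 12. The epimer is esterified with palmitic acid under Mitsunobu conditions (PPh3, DIAD, THF, 0 °C) with inversion at C1, so both portions return to the route at palmitate 19.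

**Step 13.** The two adjacent secondary tert-butyldimethylsilyl ethers may be cleaved too slowly, and the long exposure then allows migration of the palmitoyl group from the C1 oxygen to the freed C3 hydroxyl, or solvolysis at C1. The fallback changes the protecting-group plan so that the last step needs only very mild acid. It sets out from hemiketal 14, which is desilylated before any ester is present (HF·pyridine, THF) to the triol hemiketal F5. Excess TESCl with imidazole and DMAP in DMF then silylates all three hydroxyls with ring opening to the tris(triethylsilyl) ketone F6. CBS reduction as in step 11 gives the (1R)-alcohol F7, and acylation with palmitoyl chloride 18 as in step 12 gives the tris(triethylsilyl) palmitate F8. Removal of the three triethylsilyl groups with AcOH/THF/H2O at rt returns to the route at target 20.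

## Further compounds

F1 | step 8 | 3,4-bis-O-(tert-butyldimethylsilyl)-1-(4,4,5,5-tetramethyl-1,3,2-dioxaborolan-2-yl)-L-fucal | C[C@@H]1OC(B2OC(C)(C)C(C)(C)O2)=C[C@H](O[Si](C)(C)C(C)(C)C)[C@@H]1O[Si](C)(C)C(C)(C)C
F2 | step 10 | 1,3-dithiane (propane-1,3-diyl dithioketal) of hydroxy ketone 15, free C5 hydroxyl, chain configuration as in 15 | S1CCCSC1(C[C@H](O[Si](C)(C)C(C)(C)C)[C@H](O[Si](C)(C)C(C)(C)C)[C@H](C)O)c1coc(Cc2cnco2)n1
F3 | step 10 | 1,3-dithiane (propane-1,3-diyl dithioketal) of ketone 16, C5 O-triethylsilyl | S1CCCSC1(C[C@H](O[Si](C)(C)C(C)(C)C)[C@H](O[Si](C)(C)C(C)(C)C)[C@H](C)O[Si](CC)(CC)CC)c1coc(Cc2cnco2)n1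
F4 | step 11 | (1S,3S,4R,5S)-3,4-bis(tert-butyldimethylsilyloxy)-1-[2-(1,3-oxazol-5-ylmethyl)-1,3-oxazol-4-yl]-5-(triethylsilyloxy)hexan-1-ol | O[C@@H](C[C@H](O[Si](C)(C)C(C)(C)C)[C@H](O[Si](C)(C)C(C)(C)C)[C@H](C)O[Si](CC)(CC)CC)c1coc(Cc2cnco2)n1
F5 | step 13 | 1-C-[2-(1,3-oxazol-5-ylmethyl)-1,3-oxazol-4-yl]-2,6-dideoxy-L-lyxo-hexopyranose (hemiketal, both anomers) | C[C@@H]1OC(O)(c2coc(Cc3cnco3)n2)C[C@H](O)[C@@H]1O
F6 | step 13 | (3S,4R,5S)-1-[2-(1,3-oxazol-5-ylmethyl)-1,3-oxazol-4-yl]-3,4,5-tris(triethylsilyloxy)hexan-1-one | O=C(C[C@H](O[Si](CC)(CC)CC)[C@H](O[Si](CC)(CC)CC)[C@H](C)O[Si](CC)(CC)CC)c1coc(Cc2cnco2)n1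
F7 | step 13 | (1R,3S,4R,5S)-1-[2-(1,3-oxazol-5-ylmethyl)-1,3-oxazol-4-yl]-3,4,5-tris(triethylsilyloxy)hexan-1-ol | O[C@H](C[C@H](O[Si](CC)(CC)CC)[C@H](O[Si](CC)(CC)CC)[C@H](C)O[Si](CC)(CC)CC)c1coc(Cc2cnco2)n1
F8 | step 13 | (1R,3S,4R,5S)-1-[2-(1,3-oxazol-5-ylmethyl)-1,3-oxazol-4-yl]-3,4,5-tris(triethylsilyloxy)hexyl hexadecanoate | CCCCCCCCCCCCCCCC(=O)O[C@H](C[C@H](O[Si](CC)(CC)CC)[C@H](O[Si](CC)(CC)CC)[C@H](C)O[Si](CC)(CC)CC)c1coc(Cc2cnco2)n1
A1 | alternative 1 | fully protected bis-oxazole polyol (C1 O-triethylsilyl, C3 O-tert-butyldimethylsilyl, C4/C5 acetonide) | CC[Si](CC)(CC)O[C@H](C[C@H](O[Si](C)(C)C(C)(C)C)[C@@H]1OC(C)(C)O[C@H]1C)c1coc(Cc2cnco2)n1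
A2 | alternative 1 | protected oct-1-yne-3,5,6,7-tetraol (3-O-triethylsilyl, 5-O-tert-butyldimethylsilyl, 6,7-O-isopropylidene; configuration as in the target chain) | C#C[C@H](O[Si](CC)(CC)CC)C[C@H](O[Si](C)(C)C(C)(C)C)[C@@H]1OC(C)(C)O[C@H]1C
A3 | alternative 1 | 8-methylquinoline N-oxide | Cc1cccc2ccc[n+]([O-])c12
A4 | alternative 2 | (1R,5S)-5-(tert-butyldiphenylsilyloxy)-1-[2-(1,3-oxazol-5-ylmethyl)-1,3-oxazol-4-yl]hex-3-yn-1-yl hexadecanoate | CCCCCCCCCCCCCCCC(=O)O[C@H](CC#C[C@H](C)O[Si](c1ccccc1)(c1ccccc1)C(C)(C)C)c1coc(Cc2cnco2)n1
A5 | alternative 2 | (5S)-5-(tert-butyldiphenylsilyloxy)-1-[2-(1,3-oxazol-5-ylmethyl)-1,3-oxazol-4-yl]hex-3-yn-1-ol (both C1 epimers) | OC(CC#C[C@H](C)O[Si](c1ccccc1)(c1ccccc1)C(C)(C)C)c1coc(Cc2cnco2)n1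
A6 | alternative 2 | 4-chlorophenyl palmitate | CCCCCCCCCCCCCCCC(=O)Oc1ccc(Cl)cc1
A7 | alternative 3 | protected target (C3 O-tert-butyldimethylsilyl, C4/C5 acetonide) | CCCCCCCCCCCCCCCC(=O)O[C@H](C[C@H](O[Si](C)(C)C(C)(C)C)[C@@H]1OC(C)(C)O[C@H]1C)c1coc(Cc2cnco2)n1
A8 | alternative 3 | 2-chloro ring A fragment with the palmitoylated, protected chain | CCCCCCCCCCCCCCCC(=O)O[C@H](C[C@H](O[Si](C)(C)C(C)(C)C)[C@@H]1OC(C)(C)O[C@H]1C)c1coc(Cl)n1
A9 | alternative 3 | 5-(chloromethyl)-1,3-oxazole | ClCc1cnco1
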